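Locants follow the target's carbon chain: C1 acetyl CH3, C2 acetyl C=O, C3, C4, C5=C6, C7, C8, C9, C10=C11, C12 (amide C=O), N13, C14–C16, C17, N18, C19 (lactam C=O), C20, C21 (enol C), C22 (ketone), C23=C24, C25, C26, C27, C28, C29, C30 (CHCH3), C31.
Enabling feature: cyclohexene ring B (C4, C5, C6, C7, C27, C28) has its alkene C5=C6 opposite the C27–C28 bond and is fused through C4–C28 to cyclopentane A (C3, C4, C28, C29, C30) and through C7–C27 to cyclopentane C (C7, C8, C25, C26, C27) in a trans-anti-cis array. This is the retron of a transannular Diels–Alder reaction of a 12-membered E,E,E-triene.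
Cuts, last to first: C4–C28 and C7–C27 (Diels–Alder) with C5–C6 (Suzuki closure of the temporary 12-ring); C20–C21 (Lacey–Dieckmann) and N18–C19 (acylketene lactamisation); C10=C11 and C23=C24 (two olefinations); C25–C26 (lactone enolate allylation).
Forward: chain C26–C5 (allyl bromide/vinyl boronate 16) and iodovinyl lactone 21 are joined to 23, then the 17-membered lactam, then the tetramic acid with the 16-membered lactam, then one operation closes the 12-ring and rings A, B and C, then deprotection.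
Stereochemistry: C30 from 1; C3 by Evans aldol; C8 by Rh/(S)-BINAP conjugate addition; C25 by trans-alkylation of the lactone; C17 from L-ornithine; C4, C7, C27, C28 from the alkene geometries and the four tether stereocentres in the cycloaddition.

Key step: step 26

Remark: (diphenoxyphosphoryl)acetic acid 30 and methyl (S)-hydrogen 3-methylglutarate 1 are taken as purchasable, and the tetramic acid is drawn throughout in the enol tautomer of the target.

Step 1
Reactants: 1 (3S)-5-methoxy-3-methyl-5-oxopentanoic acid; 2 (4S)-4-benzyl-1,3-oxazolidin-2-one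
Product: 4 methyl (3S)-5-[(4S)-4-benzyl-2-oxo-1,3-oxazolidin-3-yl]-3-methyl-5-oxopentanoate, via mixed pivalic anhydride 3 (not isolated)
Conditions: PivCl, Et3N, THF, −20 °C; then 2, LiCl, 23 °C
Reagents that add atoms: none
Why: N-acylation of the oxazolidinone through the mixed pivalic anhydride should take place at the unhindered acyl carbon only and leave the methyl ester and the C30 stereocentre untouched.

Step 2
Reactants: 4 methyl (3S)-5-[(4S)-4-benzyl-2-oxo-1,3-oxazolidin-3-yl]-3-methyl-5-oxopentanoate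
Product: 6 methyl (3R,4S,5R)-4-{[(4S)-4-benzyl-2-oxo-1,3-oxazolidin-3-yl]carbonyl}-5-hydroxy-3-methylhexanoate, via Z-boron enolate 5 (not isolated)
Conditions: Bu2BOTf, iPr2NEt, CH2Cl2, −78 to 0 °C; then MeCHO, −78 to 0 °C; then pH 7 buffer, MeOH, H2O2
Reagents that add atoms: acetaldehyde, CC=O
Why: In the Evans syn-aldol reaction the Z-boron enolate should react through a chair transition state on the face away from the benzyl group, which sets C3 under auxiliary control irrespective of the C30 centre.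

Step 3
Reactants: 6 methyl (3R,4S,5R)-4-{[(4S)-4-benzyl-2-oxo-1,3-oxazolidin-3-yl]carbonyl}-5-hydroxy-3-methylhexanoate
Product: 7 methyl (3R,4S)-4-{[(4S)-4-benzyl-2-oxo-1,3-oxazolidin-3-yl]carbonyl}-3-methyl-5-oxohexanoate
Conditions: Dess–Martin periodinane, NaHCO3, CH2Cl2, 0 to 23 °C
Reagents that add atoms: none
Why: Dess–Martin oxidation should give the β-keto imide, in which allylic strain holds the C3–H in the imide plane so that C3 does not epimerise.

Step 4
Reactants: 7 methyl (3R,4S)-4-{[(4S)-4-benzyl-2-oxo-1,3-oxazolidin-3-yl]carbonyl}-3-methyl-5-oxohexanoate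
Product: 8 methyl (3R,4S)-5-[(4S)-4-benzyl-2-oxo-1,3-oxazolidin-3-yl]-3-methyl-4-(2-methyl-1,3-dioxolan-2-yl)-5-oxopentanoate
Conditions: Me3SiOCH2CH2OSiMe3, Me3SiOTf (5 mol %), CH2Cl2, −78 to −20 °C
Reagents that add atoms: 1,2-bis(trimethylsilyloxy)ethane, C[Si](C)(C)OCCO[Si](C)(C)C
Why: Noyori acetalisation under aprotic silyl triflate catalysis should mask the methyl ketone as a dioxolane without enolising C3, so that the acetyl group cannot later conjugate with the C4=C5 alkene.

Step 5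
Reactants: 8 methyl (3R,4S)-5-[(4S)-4-benzyl-2-oxo-1,3-oxazolidin-3-yl]-3-methyl-4-(2-methyl-1,3-dioxolan-2-yl)-5-oxopentanoate
Product: 10 (4R,5R)-4-methyl-5-(2-methyl-1,3-dioxolan-2-yl)oxan-2-one, via hydroxy ester 9 (not isolated)
Conditions: NaBH4, THF/H2O (4:1), 0 to 23 °C; then DBU (cat.), PhMe, 60 °C
Reagents that add atoms: none
Why: Borohydride in wet THF should reduce the exocyclic imide carbonyl to the primary alcohol while the methyl ester survives, and 6-exo-trig lactonisation of the δ-hydroxy ester then differentiates the two chain ends and returns auxiliary 2.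

Step 6
Reactants: 10 (4R,5R)-4-methyl-5-(2-methyl-1,3-dioxolan-2-yl)oxan-2-one
Product: 11 (4R,5R)-4-methyl-5-(2-methyl-1,3-dioxolan-2-yl)oxan-2-ol (anomer mixture)
Conditions: iBu2AlH, CH2Cl2, −78 °C
Reagents that add atoms: none
Why: Partial reduction of a δ-lactone should stop at the lactol because the tetrahedral aluminate is stable at −78 °C.

Step 7
Reactants: 11 (4R,5R)-4-methyl-5-(2-methyl-1,3-dioxolan-2-yl)oxan-2-ol
Product: 12 methyl (2E,5R,6R)-7-hydroxy-5-methyl-6-(2-methyl-1,3-dioxolan-2-yl)hept-2-enoate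
Conditions: Ph3P=CHCO2Me, PhMe, 80 °C
Reagents that add atoms: methyl (triphenylphosphoranylidene)acetate, COC(=O)C=P(c1ccccc1)(c1ccccc1)c1ccccc1
Why: The Wittig reaction of the stabilised ylide with the open hydroxy aldehyde form of the lactol should give the E-enoate (C27=C28) and free the C4 alcohol, and the base-free medium avoids oxa-Michael reclosure.

Step 8
Reactants: 12 methyl (2E,5R,6R)-7-hydroxy-5-methyl-6-(2-methyl-1,3-dioxolan-2-yl)hept-2-enoate
Product: 13 methyl (2E,5R,6R)-5-methyl-6-(2-methyl-1,3-dioxolan-2-yl)-7-oxohept-2-enoate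
Conditions: Dess–Martin periodinane, NaHCO3, CH2Cl2, 0 °C
Reagents that add atoms: none
Why: Buffered Dess–Martin oxidation should give the α-branched aldehyde without epimerising C3.

Step 9
Reactants: 13 methyl (2E,5R,6R)-5-methyl-6-(2-methyl-1,3-dioxolan-2-yl)-7-oxohept-2-enoate
Product: 14 methyl (2E,5R,6R,7E)-5-methyl-6-(2-methyl-1,3-dioxolan-2-yl)-8-(4,4,5,5-tetramethyl-1,3,2-dioxaborolan-2-yl)octa-2,7-dienoate
Conditions: CrCl2, LiI, Cl2CHBpin, THF, 23 °C
Reagents that add atoms: 2-(dichloromethyl)-4,4,5,5-tetramethyl-1,3,2-dioxaborolane, ClC(Cl)B1OC(C)(C)C(C)(C)O1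
Why: The Takai–Utimoto olefination with the geminal dichromium boryl carbenoid should convert the aldehyde into the E-alkenyl boronate (C4=C5) and tolerates the enoate and the dioxolane.

Step 10
Reactants: 14 methyl (2E,5R,6R,7E)-5-methyl-6-(2-methyl-1,3-dioxolan-2-yl)-8-(4,4,5,5-tetramethyl-1,3,2-dioxaborolan-2-yl)octa-2,7-dienoate
Product: 15 (2E,5R,6R,7E)-5-methyl-6-(2-methyl-1,3-dioxolan-2-yl)-8-(4,4,5,5-tetramethyl-1,3,2-dioxaborolan-2-yl)octa-2,7-dien-1-ol
Conditions: iBu2AlH, CH2Cl2, −78 °C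
Reagents that add atoms: none
Why: 1,2-Reduction of the enoate by two hydride transfers should give the E-allylic alcohol, and the pinacol boronate is inert to the hydride at −78 °C.

Step 11
Reactants: 15 (2E,5R,6R,7E)-5-methyl-6-(2-methyl-1,3-dioxolan-2-yl)-8-(4,4,5,5-tetramethyl-1,3,2-dioxaborolan-2-yl)octa-2,7-dien-1-ol
Product: 16 2-[(1E,3R,4R,6E)-8-bromo-4-methyl-3-(2-methyl-1,3-dioxolan-2-yl)octa-1,6-dien-1-yl]-4,4,5,5-tetramethyl-1,3,2-dioxaborolane
Conditions: CBr4, PPh3, 2,6-lutidine, CH2Cl2, 0 °C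
Reagents that add atoms: tetrabromomethane, BrC(Br)(Br)Br
Why: The Appel reaction should displace the primary allylic alkoxyphosphonium by bromide in an SN2 sense without allylic transposition, and the lutidine protects the dioxolane.

Step 12
Reactants: 17 ethynyltrimethylsilane
Product: 18 trimethyl[(E)-2-(4,4,5,5-tetramethyl-1,3,2-dioxaborolan-2-yl)ethenyl]silane
Conditions: pinacolborane, Cp2Zr(H)Cl (5 mol %), Et3N (10 mol %), neat, 60 °C
Reagents that add atoms: pinacolborane, [H]B1OC(C)(C)C(C)(C)O1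
Why: Zirconium-catalysed syn hydroboration of the terminal alkyne should place boron on the terminal carbon and give the E-β-silylvinyl boronate.

Step 13
Reactants: 19 5,6-dihydro-2H-pyran-2-one; 18 trimethyl[(E)-2-(4,4,5,5-tetramethyl-1,3,2-dioxaborolan-2-yl)ethenyl]silane
Product: 20 (4S)-4-[(E)-2-(trimethylsilyl)ethenyl]oxan-2-one
Conditions: Rh(acac)(C2H4)2 (3 mol %), (S)-BINAP (3.3 mol %), K2CO3 (10 mol %), 1,4-dioxane/H2O (10:1), 80 °C
Reagents that add atoms: none
Why: In the Hayashi–Miyaura conjugate addition the alkenyl group is transferred from boron (not silicon) to rhodium and then to the β-carbon of the lactone, and the (S)-BINAP complex should select the face that gives S at C8.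

Step 14
Reactants: 20 (4S)-4-[(E)-2-(trimethylsilyl)ethenyl]oxan-2-one
Product: 21 (4S)-4-[(E)-2-iodoethenyl]oxan-2-one
Conditions: N-iodosuccinimide, (CF3)2CHOH, 0 °C
Reagents that add atoms: N-iodosuccinimide, O=C1CCC(=O)N1I
Why: Ipso-iododesilylation through the β-silyl cation should replace silicon by iodine with retention of the E geometry.

Step 15
Reactants: 21 (4S)-4-[(E)-2-iodoethenyl]oxan-2-one; 16 2-[(1E,3R,4R,6E)-8-bromo-4-methyl-3-(2-methyl-1,3-dioxolan-2-yl)octa-1,6-dien-1-yl]-4,4,5,5-tetramethyl-1,3,2-dioxaborolane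
Product: 23 (3R,4S)-4-[(E)-2-iodoethenyl]-3-[(2E,5R,6R,7E)-5-methyl-6-(2-methyl-1,3-dioxolan-2-yl)-8-(4,4,5,5-tetramethyl-1,3,2-dioxaborolan-2-yl)octa-2,7-dien-1-yl]oxan-2-one, via lithium enolate 22 (not isolated)
Conditions: LiN(iPr)2, THF, −78 °C; then 16, DMPU, −78 to −40 °C
Reagents that add atoms: none
Why: SN2 alkylation of the δ-lactone lithium enolate by the allylic bromide should occur anti to the C8 substituent and give the trans-3,4-disubstituted lactone, which sets C25 and joins the two fragments with the E-C27=C28 alkene in place.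

Step 16
Reactants: 24 2,2,6-trimethyl-4H-1,3-dioxin-4-one
Product: 26 diethyl [(2,2-dimethyl-4-oxo-4H-1,3-dioxin-6-yl)methyl]phosphonate, via lithium dienolate 25 (not isolated)
Conditions: LiN(iPr)2 (2.2 equiv), THF, −78 °C; then ClP(O)(OEt)2; aq NH4Cl
Reagents that add atoms: diethyl chlorophosphate, CCOP(=O)(Cl)OCC
Why: The extended dienolate should be phosphorylated at its γ-carbon, and the second equivalent of base takes up the more acidic product.

Step 17
Reactants: 27 methyl N5-(tert-butoxycarbonyl)-L-ornithinate hydrochloride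
Product: 28 methyl N5-(tert-butoxycarbonyl)-N2-(2,4-dimethoxybenzyl)-L-ornithinate
Conditions: 2,4-(MeO)2C6H3CHO, Et3N, NaBH(OAc)3, ClCH2CH2Cl, 23 °C
Reagents that add atoms: 2,4-dimethoxybenzaldehyde, COc1ccc(C=O)c(OC)c1
Why: Reductive amination should mono-benzylate the α-amine, since the triacetoxyborohydride reduces the iminium ion faster than the aldehyde, and C17 is not touched.

Step 18
Reactants: 28 methyl N5-(tert-butoxycarbonyl)-N2-(2,4-dimethoxybenzyl)-L-ornithinate
Product: 29 methyl N2-(2,4-dimethoxybenzyl)-L-ornithinate dihydrochloride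
Conditions: HCl (4 M in 1,4-dioxane), 0 to 23 °C
Reagents that add atoms: hydrogen chloride, Cl
Why: Anhydrous acidolysis should remove the tert-butyl carbamate while the benzylic amine and the methyl ester survive, and the salt form prevents lactamisation of the diamine ester.

Step 19
Reactants: 29 methyl N2-(2,4-dimethoxybenzyl)-L-ornithinate dihydrochloride; 30 (diphenoxyphosphoryl)acetic acid
Product: 31 methyl N2-(2,4-dimethoxybenzyl)-N5-[(diphenoxyphosphoryl)acetyl]-L-ornithinate
Conditions: EDC·HCl, HOBt, iPr2NEt, CH2Cl2, 0 °C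
Reagents that add atoms: none
Why: Carbodiimide coupling should acylate the unhindered primary δ-amine in preference to the hindered secondary α-amine, which stays free for the later lactamisation.

Step 20
Reactants: 23 (3R,4S)-4-[(E)-2-iodoethenyl]-3-[(2E,5R,6R,7E)-5-methyl-6-(2-methyl-1,3-dioxolan-2-yl)-8-(4,4,5,5-tetramethyl-1,3,2-dioxaborolan-2-yl)octa-2,7-dien-1-yl]oxan-2-one
Product: 32 the corresponding oxan-2-ol (lactol at C24, anomer mixture)
Conditions: iBu2AlH, CH2Cl2, −78 °C
Reagents that add atoms: none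
Why: Partial reduction of the lactone at −78 °C should stop at the lactol and leave the alkenyl iodide, the alkenyl boronate and the dioxolane intact.

Step 21
Reactants: 32 lactol of 23; 26 diethyl [(2,2-dimethyl-4-oxo-4H-1,3-dioxin-6-yl)methyl]phosphonate
Product: 33 C10 alcohol with the chain C8–C25–C24=C23 ending in a 2,2-dimethyl-4-oxo-4H-1,3-dioxin-6-yl group, (E)-2-iodoethenyl on C8 and the boronate chain on C25 (3R,8S,25S,30R)
Conditions: LiN(SiMe3)2, THF, −78 to 0 °C
Reagents that add atoms: none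
Why: The Horner–Wadsworth–Emmons reaction of the stabilised phosphonate anion with the open aldehyde form of the lactol should give the E-alkene C23=C24, and the dienyl dioxinone is too poor an acceptor for the freed C10 alkoxide to add back.

Step 22
Reactants: 33 C10 alcohol dioxinone
Product: 34 the corresponding C10 aldehyde
Conditions: Dess–Martin periodinane, NaHCO3, CH2Cl2, 0 °C
Reagents that add atoms: none
Why: Buffered Dess–Martin oxidation of the primary alcohol should leave the dioxinone, the dioxolane, the iodide and the boronate untouched.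

Step 23
Reactants: 34 C10 aldehyde dioxinone; 31 methyl N2-(2,4-dimethoxybenzyl)-N5-[(diphenoxyphosphoryl)acetyl]-L-ornithinate
Product: 35 open-chain (10Z)-enamide carrying the N18-(2,4-dimethoxybenzyl)ornithine methyl ester and the dioxinone (3R,8S,17S,25S,30R)
Conditions: KOtBu, THF, −78 to −40 °C
Reagents that add atoms: none
Why: In the Ando variant of the Horner–Wadsworth–Emmons reaction the electron-poor phenoxy groups make the syn oxaphosphetane collapse before it can equilibrate, which should give the Z-enamide C10=C11 and bring in the whole ornithine unit.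

Step 24
Reactants: 35 open-chain (10Z)-enamide dioxinone
Product: 37 17-membered macrocyclic β-keto amide (N18–C19 closed; methyl ester on C17), via acylketene 36 (not isolated)
Conditions: PhMe (0.5 mM), 110 °C
Reagents that add atoms: none
Why: Retro-[4+2] loss of acetone from the dioxinone should give an acylketene that is captured within the molecule by the secondary N18 amine, and high dilution favours the 17-membered ring over oligomers.

Step 25
Reactants: 37 17-membered macrocyclic β-keto amide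
Product: 38 N18-(2,4-dimethoxybenzyl) tetramic acid in the 16-membered macrolactam, with (E)-2-iodoethenyl on C8 and the dioxolane/boronate chain on C25 (3R,8S,17S,25S,30R)
Conditions: KOtBu, tBuOH/THF, 0 to 23 °C; then dilute HCl to pH 5, 0 °C
Reagents that add atoms: none
Why: In the Lacey–Dieckmann cyclisation the C20 enolate should attack the C21 ester (5-exo-trig), helped by the N-benzyl group that favours the reactive amide rotamer, and the product is held as its stabilised enolate so that C17 keeps its configuration.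

Step 26
Reactants: 38 N18-(2,4-dimethoxybenzyl) tetramic acid macrolactam
Product: 40 N18-(2,4-dimethoxybenzyl) C2-ethylene ketal of the target (3R,4R,7R,8S,17S,25S,27R,28R,30R), via macrocyclic triene 39 (not isolated)
Conditions: Pd(PPh3)4 (20 mol %), TlOEt, degassed THF/H2O (4:1), 0.5 mM, 23 °C; then pH 7 buffer, PhMe, 100 °C
Reagents that add atoms: none
Why: Zerovalent palladium inserts into the C6–I bond, the TlOEt-activated C5 boronate transmetalates and reductive elimination joins C5 to C6 with retention of both alkene geometries, which should give the 12-membered (4E,6E,27E)-triene 39 with the diene C4=C5–C6=C7 facing the alkene C27=C28 across the ring; warming should then bring about a concerted suprafacial transannular [4+2] cycloaddition. The closest known reaction type is the Suzuki–Miyaura macrocyclisation of an alkenyl iodide onto an alkenyl boronate followed by the transannular Diels–Alder reaction of the resulting macrocyclic triene. The temporary 12-membered ring closes end to end by sp2–sp2 coupling; ring B then closes as the six-membered ring of the cycloaddition, ring A through the new C4–C28 bond with its tether C3–C30–C29 anti to the diene (trans fusion), and ring C through the new C7–C27 bond with its tether C8–C25–C26 syn to the diene (cis fusion). The E,E-diene forces H4 and H7 cis and the E-alkene forces H27 and H28 trans, so only trans-anti-cis tricycles can form; the diene face is fixed by the allylic centres C3 and C8, whose dioxolanyl and C9 substituents stay pseudo-equatorial and anti to the diene (setting C4 and C7), and the orientation of the dienophile is fixed by C30 and C25, whose methyl and C24 substituents end up cis-1,3 to the substituents at C28 and C27 only in the arrangement that leads to 40 (setting C28 and C27). The step needs ring closure to outrun oligomerisation, which the 0.5 mM dilution should secure, and it needs the diene to take C27=C28 as its only partner, which is secured because the enone and enamide alkenes sit two atoms from the diene and cannot reach it.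

Step 27
Reactants: 40 N18-(2,4-dimethoxybenzyl) C2-ethylene ketal of the target
Product: 41 target CNP0320820.1 (3R,4R,7R,8S,17S,25S,27R,28R,30R; 10Z,23E)
Conditions: CF3CO2H/H2O (95:5), 23 °C
Reagents that add atoms: water, O
Why: Acidolysis should cleave the electron-rich benzyl group from the lactam nitrogen and hydrolyse the dioxolane to the acetyl group in one operation, and the absence of base keeps C3 from epimerising.

Compound list
1 | (3S)-5-methoxy-3-methyl-5-oxopentanoic acid (methyl (S)-hydrogen 3-methylglutarate) | COC(=O)C[C@@H](C)CC(=O)O | starting material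
2 | (4S)-4-benzyl-1,3-oxazolidin-2-one | O=C1N[C@@H](Cc2ccccc2)CO1 | starting material
3 | mixed anhydride of 1 with pivalic acid | COC(=O)C[C@@H](C)CC(=O)OC(=O)C(C)(C)C | intermediate
4 | methyl (3S)-5-[(4S)-4-benzyl-2-oxo-1,3-oxazolidin-3-yl]-3-methyl-5-oxopentanoate | COC(=O)C[C@@H](C)CC(=O)N1[C@@H](Cc2ccccc2)COC1=O | intermediate
5 | (Z)-dibutylboron enolate of 4 | COC(=O)C[C@@H](C)/C=C(\OB(CCCC)CCCC)N1[C@@H](Cc2ccccc2)COC1=O | intermediate
6 | methyl (3R,4S,5R)-4-{[(4S)-4-benzyl-2-oxo-1,3-oxazolidin-3-yl]carbonyl}-5-hydroxy-3-methylhexanoate | COC(=O)C[C@@H](C)[C@@H]([C@@H](C)O)C(=O)N1[C@@H](Cc2ccccc2)COC1=O | intermediate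
7 | methyl (3R,4S)-4-{[(4S)-4-benzyl-2-oxo-1,3-oxazolidin-3-yl]carbonyl}-3-methyl-5-oxohexanoate | COC(=O)C[C@@H](C)[C@@H](C(C)=O)C(=O)N1[C@@H](Cc2ccccc2)COC1=O | intermediate
8 | methyl (3R,4S)-5-[(4S)-4-benzyl-2-oxo-1,3-oxazolidin-3-yl]-3-methyl-4-(2-methyl-1,3-dioxolan-2-yl)-5-oxopentanoate | COC(=O)C[C@@H](C)[C@@H](C1(C)OCCO1)C(=O)N2[C@@H](Cc3ccccc3)COC2=O | intermediate
9 | methyl (3R,4R)-5-hydroxy-3-methyl-4-(2-methyl-1,3-dioxolan-2-yl)pentanoate | COC(=O)C[C@@H](C)[C@@H](C1(C)OCCO1)CO | intermediate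
10 | (4R,5R)-4-methyl-5-(2-methyl-1,3-dioxolan-2-yl)oxan-2-one | O=C1C[C@@H](C)[C@@H](C2(C)OCCO2)CO1 | intermediate
11 | (4R,5R)-4-methyl-5-(2-methyl-1,3-dioxolan-2-yl)oxan-2-ol (anomer mixture) | OC1C[C@@H](C)[C@@H](C2(C)OCCO2)CO1 | intermediate
12 | methyl (2E,5R,6R)-7-hydroxy-5-methyl-6-(2-methyl-1,3-dioxolan-2-yl)hept-2-enoate | COC(=O)/C=C/C[C@@H](C)[C@@H](C1(C)OCCO1)CO | intermediate
13 | methyl (2E,5R,6R)-5-methyl-6-(2-methyl-1,3-dioxolan-2-yl)-7-oxohept-2-enoate | COC(=O)/C=C/C[C@@H](C)[C@@H](C1(C)OCCO1)C=O | intermediate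
14 | methyl (2E,5R,6R,7E)-5-methyl-6-(2-methyl-1,3-dioxolan-2-yl)-8-(4,4,5,5-tetramethyl-1,3,2-dioxaborolan-2-yl)octa-2,7-dienoate | COC(=O)/C=C/C[C@@H](C)[C@@H](C1(C)OCCO1)/C=C/B2OC(C)(C)C(C)(C)O2 | intermediate
15 | (2E,5R,6R,7E)-5-methyl-6-(2-methyl-1,3-dioxolan-2-yl)-8-(4,4,5,5-tetramethyl-1,3,2-dioxaborolan-2-yl)octa-2,7-dien-1-ol | OC/C=C/C[C@@H](C)[C@@H](C1(C)OCCO1)/C=C/B2OC(C)(C)C(C)(C)O2 | intermediate
16 | 2-[(1E,3R,4R,6E)-8-bromo-4-methyl-3-(2-methyl-1,3-dioxolan-2-yl)octa-1,6-dien-1-yl]-4,4,5,5-tetramethyl-1,3,2-dioxaborolane | BrC/C=C/C[C@@H](C)[C@@H](C1(C)OCCO1)/C=C/B2OC(C)(C)C(C)(C)O2 | intermediate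
17 | ethynyltrimethylsilane | C[Si](C)(C)C#C | starting material
18 | trimethyl[(E)-2-(4,4,5,5-tetramethyl-1,3,2-dioxaborolan-2-yl)ethenyl]silane | C[Si](C)(C)/C=C/B1OC(C)(C)C(C)(C)O1 | intermediate
19 | 5,6-dihydro-2H-pyran-2-one | O=C1C=CCCO1 | starting material
20 | (4S)-4-[(E)-2-(trimethylsilyl)ethenyl]oxan-2-one | O=C1C[C@@H](/C=C/[Si](C)(C)C)CCO1 | intermediate
21 | (4S)-4-[(E)-2-iodoethenyl]oxan-2-one | O=C1C[C@@H](/C=C/I)CCO1 | intermediate
22 | lithium enolate of 21 | [Li]OC1=C[C@@H](/C=C/I)CCO1 | intermediate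
23 | (3R,4S)-4-[(E)-2-iodoethenyl]-3-[(2E,5R,6R,7E)-5-methyl-6-(2-methyl-1,3-dioxolan-2-yl)-8-(4,4,5,5-tetramethyl-1,3,2-dioxaborolan-2-yl)octa-2,7-dien-1-yl]oxan-2-one | O=C1[C@H](C/C=C/C[C@@H](C)[C@@H](C2(C)OCCO2)/C=C/B3OC(C)(C)C(C)(C)O3)[C@@H](/C=C/I)CCO1 | intermediate
24 | 2,2,6-trimethyl-4H-1,3-dioxin-4-one | CC1=CC(=O)OC(C)(C)O1 | starting material
25 | lithium dienolate of 24 | C=C1C=C(O[Li])OC(C)(C)O1 | intermediate
26 | diethyl [(2,2-dimethyl-4-oxo-4H-1,3-dioxin-6-yl)methyl]phosphonate | CCOP(=O)(OCC)CC1=CC(=O)OC(C)(C)O1 | intermediate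
27 | methyl N5-(tert-butoxycarbonyl)-L-ornithinate hydrochloride | COC(=O)[C@@H](N)CCCNC(=O)OC(C)(C)C.Cl | starting material
28 | methyl N5-(tert-butoxycarbonyl)-N2-(2,4-dimethoxybenzyl)-L-ornithinate | COC(=O)[C@@H](NCc1ccc(OC)cc1OC)CCCNC(=O)OC(C)(C)C | intermediate
29 | methyl N2-(2,4-dimethoxybenzyl)-L-ornithinate dihydrochloride | COC(=O)[C@@H](NCc1ccc(OC)cc1OC)CCCN.Cl.Cl | intermediate
30 | (diphenoxyphosphoryl)acetic acid | OC(=O)CP(=O)(Oc1ccccc1)Oc1ccccc1 | starting material
31 | methyl N2-(2,4-dimethoxybenzyl)-N5-[(diphenoxyphosphoryl)acetyl]-L-ornithinate | COC(=O)[C@@H](NCc1ccc(OC)cc1OC)CCCNC(=O)CP(=O)(Oc1ccccc1)Oc1ccccc1 | intermediate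
32 | lactol of 23 (oxan-2-ol, anomer mixture) | OC1[C@H](C/C=C/C[C@@H](C)[C@@H](C2(C)OCCO2)/C=C/B3OC(C)(C)C(C)(C)O3)[C@@H](/C=C/I)CCO1 | intermediate
33 | C10 alcohol with (23E)-dienyl dioxinone, iodoethenyl on C8, boronate chain on C25 (3R,8S,25S,30R) | OCC[C@H](/C=C/I)[C@@H](C/C=C/C[C@@H](C)[C@@H](C2(C)OCCO2)/C=C/B3OC(C)(C)C(C)(C)O3)/C=C/C1=CC(=O)OC(C)(C)O1 | intermediate
34 | C10 aldehyde of 33 | O=CC[C@H](/C=C/I)[C@@H](C/C=C/C[C@@H](C)[C@@H](C2(C)OCCO2)/C=C/B3OC(C)(C)C(C)(C)O3)/C=C/C1=CC(=O)OC(C)(C)O1 | intermediate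
35 | open-chain (10Z)-enamide with N18-(2,4-dimethoxybenzyl)ornithine methyl ester and dioxinone (3R,8S,17S,25S,30R) | COC(=O)[C@H](CCCNC(=O)/C=C\C[C@H](/C=C/I)[C@@H](C/C=C/C[C@@H](C)[C@@H](C2(C)OCCO2)/C=C/B3OC(C)(C)C(C)(C)O3)/C=C/C1=CC(=O)OC(C)(C)O1)NCc4ccc(OC)cc4OC | intermediate
36 | acylketene from 35 | COC(=O)[C@H](CCCNC(=O)/C=C\C[C@H](/C=C/I)[C@@H](C/C=C/C[C@@H](C)[C@@H](C2(C)OCCO2)/C=C/B3OC(C)(C)C(C)(C)O3)/C=C/C(=O)C=C=O)NCc4ccc(OC)cc4OC | intermediate
37 | 17-membered macrocyclic β-keto amide (3R,8S,17S,25S,30R) | COC(=O)[C@@H]1CCCNC(=O)/C=C\C[C@H](/C=C/I)[C@@H](C/C=C/C[C@@H](C)[C@@H](C2(C)OCCO2)/C=C/B3OC(C)(C)C(C)(C)O3)/C=C/C(=O)CC(=O)N1Cc4ccc(OC)cc4OC | intermediate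
38 | N18-(2,4-dimethoxybenzyl) tetramic acid 16-membered macrolactam with iodoethenyl on C8 and dioxolane/boronate chain on C25 (3R,8S,17S,25S,30R) | I/C=C/[C@H]1C/C=C\C(=O)NCCC[C@@H]2N(Cc3ccc(OC)cc3OC)C(=O)C(=C2O)C(=O)/C=C/[C@@H]1C/C=C/C[C@@H](C)[C@@H](C4(C)OCCO4)/C=C/B5OC(C)(C)C(C)(C)O5 | intermediate
39 | 12-membered (4E,6E,27E)-triene fused to the macrolactam at C8–C25 (C5 joined to C6; stereocentres of 38 unchanged) | CC1(OCCO1)[C@H]2/C=C/C=C/[C@H]3C/C=C\C(=O)NCCC[C@@H]4N(Cc5ccc(OC)cc5OC)C(=O)C(=C4O)C(=O)/C=C/[C@@H]3C/C=C/C[C@H]2C | intermediate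
40 | N18-(2,4-dimethoxybenzyl) C2-ethylene ketal of the target (3R,4R,7R,8S,17S,25S,27R,28R,30R) | CC1(OCCO1)[C@H]2[C@@H]3C=C[C@@H]4[C@H]5C/C=C\C(=O)NCCC[C@@H]6N(Cc7ccc(OC)cc7OC)C(=O)C(=C6O)C(=O)/C=C/[C@@H]5C[C@@H]4[C@H]3C[C@H]2C | intermediate
41 | target CNP0320820.1 (3R,4R,7R,8S,17S,25S,27R,28R,30R; 10Z,23E) | CC(=O)[C@H]1[C@@H]2C=C[C@@H]3[C@H]4C/C=C\C(=O)NCCC[C@@H]5NC(=O)C(=C5O)C(=O)/C=C/[C@@H]4C[C@@H]3[C@H]2C[C@H]1C | target

Total step count: 27. Longest linear sequence: 20 steps (steps 1–11, 15, 20–27).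

Steps most likely to fail

Step 26. The ring closure may lose to oligomerisation, the acidic and chelating acyl tetramate may sequester palladium, or the transannular cycloaddition may be too slow at a temperature the tetramate tolerates. The fallback sets out from 23 and makes the carbocycle before the macrolactam. The same Suzuki–Miyaura closure on the neutral lactone 23 (Pd(PPh3)4, TlOEt, THF/H2O, high dilution) should give the macrocyclic triene lactone F1, which can be heated freely (PhMe, up to 160 °C) to the tetracyclic lactone F2. Reduction with iBu2AlH should give the lactol F3, olefination with 26 the hydroxy dioxinone F4, and Dess–Martin oxidation the aldehyde F5. Olefination with 31 should give the Z-enamide F6, thermolysis through the acylketene F7 should give the macrocyclic β-keto amide F8, and Lacey–Dieckmann cyclisation of F8 comes back to the route at 40.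

Step 23. Z-selectivity may erode with a secondary phosphonoacetamide through equilibration of the adducts, and the amide N–H may be deprotonated in competition. The fallback sets out from 34 and builds the enamide in two bonds. Still–Gennari olefination (methyl bis(2,2,2-trifluoroethyl)phosphonoacetate, KN(SiMe3)2, 18-crown-6, THF, −78 °C) should give the Z-methyl enoate F9. Me3SnOH (ClCH2CH2Cl, 70 °C) should cleave the methyl ester without opening the dioxinone and give the Z-enoic acid F10. Carbodiimide coupling of F10 with the δ-amine of 29 comes back to the route at 35.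

Step 4. Acetalisation of the hindered β-keto imide may be slow, with enolisation (epimerisation at C3) or retro-Claisen cleavage competing. The fallback sets out from 6 and acetalises a simple ketone instead. Silylation (tBuMe2SiOTf, 2,6-lutidine) should give the silyl ether F11; NaBH4 in wet THF and then DBU should give, through the hydroxy ester F12, the silyloxy lactone F13. HF·pyridine should free the alcohol F14 and Dess–Martin oxidation should give the keto lactone F15. Noyori acetalisation of this unhindered methyl ketone comes back to the route at 10.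

Further compounds
F1 | step 26 | 12-membered (E,E,E)-triene lactone from C5–C6 coupling of 23 (not isolated) | CC1(OCCO1)[C@H]2/C=C/C=C/[C@H]3CCOC(=O)[C@@H]3C/C=C/C[C@H]2C
F2 | step 26 | tetracyclic lactone (rings A, B, C and the δ-lactone, dioxolane in place) | CC1(OCCO1)[C@H]2[C@@H]3C=C[C@@H]4[C@H]5CCOC(=O)[C@@H]5C[C@@H]4[C@H]3C[C@H]2C
F3 | step 26 | lactol of F2 | CC1(OCCO1)[C@H]2[C@@H]3C=C[C@@H]4[C@H]5CCOC(O)[C@@H]5C[C@@H]4[C@H]3C[C@H]2C
F4 | step 26 | tricyclic C10 alcohol with (23E)-dienyl dioxinone | CC1(OCCO1)[C@H]2[C@@H]3C=C[C@@H]4[C@@H](CCO)[C@H](/C=C/C5=CC(=O)OC(C)(C)O5)C[C@@H]4[C@H]3C[C@H]2C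
F5 | step 26 | C10 aldehyde of F4 | CC1(OCCO1)[C@H]2[C@@H]3C=C[C@@H]4[C@@H](CC=O)[C@H](/C=C/C5=CC(=O)OC(C)(C)O5)C[C@@H]4[C@H]3C[C@H]2C
F6 | step 26 | tricyclic (10Z)-enamide with ornithine ester and dioxinone | CC1(OCCO1)[C@H]2[C@@H]3C=C[C@@H]4[C@@H](C/C=C\C(=O)NCCC[C@H](NCc6ccc(OC)cc6OC)C(=O)OC)[C@H](/C=C/C5=CC(=O)OC(C)(C)O5)C[C@@H]4[C@H]3C[C@H]2C
F7 | step 26 | acylketene from F6 (not isolated) | CC1(OCCO1)[C@H]2[C@@H]3C=C[C@@H]4[C@@H](C/C=C\C(=O)NCCC[C@H](NCc6ccc(OC)cc6OC)C(=O)OC)[C@H](/C=C/C(=O)C=C=O)C[C@@H]4[C@H]3C[C@H]2C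
F8 | step 26 | tricyclic 17-membered β-keto amide | CC1(OCCO1)[C@H]2[C@@H]3C=C[C@@H]4[C@H]5C/C=C\C(=O)NCCC[C@@H](C(=O)OC)N(Cc6ccc(OC)cc6OC)C(=O)CC(=O)/C=C/[C@@H]5C[C@@H]4[C@H]3C[C@H]2C
F9 | step 23 | (10Z)-methyl enoate from 34 | COC(=O)/C=C\C[C@H](/C=C/I)[C@@H](C/C=C/C[C@@H](C)[C@@H](C2(C)OCCO2)/C=C/B3OC(C)(C)C(C)(C)O3)/C=C/C1=CC(=O)OC(C)(C)O1
F10 | step 23 | (10Z)-enoic acid from F9 | OC(=O)/C=C\C[C@H](/C=C/I)[C@@H](C/C=C/C[C@@H](C)[C@@H](C2(C)OCCO2)/C=C/B3OC(C)(C)C(C)(C)O3)/C=C/C1=CC(=O)OC(C)(C)O1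
F11 | step 4 | tert-butyldimethylsilyl ether of 6 | COC(=O)C[C@@H](C)[C@@H]([C@@H](C)O[Si](C)(C)C(C)(C)C)C(=O)N1[C@@H](Cc2ccccc2)COC1=O
F12 | step 4 | methyl (3R,4R,5R)-5-(tert-butyldimethylsilyloxy)-4-(hydroxymethyl)-3-methylhexanoate (not isolated) | COC(=O)C[C@@H](C)[C@@H]([C@@H](C)O[Si](C)(C)C(C)(C)C)CO
F13 | step 4 | (4R,5R)-5-[(1R)-1-(tert-butyldimethylsilyloxy)ethyl]-4-methyloxan-2-one | O=C1C[C@@H](C)[C@@H]([C@@H](C)O[Si](C)(C)C(C)(C)C)CO1
F14 | step 4 | (4R,5R)-5-[(1R)-1-hydroxyethyl]-4-methyloxan-2-one | O=C1C[C@@H](C)[C@@H]([C@@H](C)O)CO1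
F15 | step 4 | (4R,5R)-5-acetyl-4-methyloxan-2-one | O=C1C[C@@H](C)[C@@H](C(C)=O)CO1
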